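The starting material outweighed the catalyst 200 to one, so each catalyst had to turn over that many times to consume the charge.

| flask | starting material | reagent | scavenger | free catalyst | time |
|---|---|---|---|---|---|
| summer | 0.0020 M | 2.20 mM | 1.60 mM | 10 µM | 1.5 min |
| noon | 0.0020 M | 2.20 mM | 2.40 mM | 10 µM | 1.5 min |
| spring | 0.0020 M | 2.20 mM | 3.60 mM | 10 µM | 1.5 min |

- part of the starting material that has reacted at the end, summer
- part of the starting material that has reacted at the end, noon
- part of the starting material that has reacted at the end, spring
- what raising the concentration of scavenger from its lowest to its highest value here does to the part of the starting material that has reacted (changes below 5 percentage points count as none) (it falls / it rises / no change)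

    reagent + free catalyst → catalyst intermediate A (k1 = 35000 L mol⁻¹ s⁻¹)
    starting material + catalyst intermediate A → catalyst intermediate B (k2 = 5600 L mol⁻¹ s⁻¹)
    catalyst intermediate B ⇌ released group + catalyst intermediate C (K3 = 6.4 × 10⁻⁴ M, k3 = 5.1 s⁻¹)
    catalyst intermediate C ⇌ free catalyst + product (K4 = 0.0035 M, k4 = 40 s⁻¹)
    starting material + released group ⇌ idle adduct, settled at all times (K5 = 210 L mol⁻¹)
    scavenger + released group → scavenged by-product (k6 = 760 L mol⁻¹ s⁻¹)

I priced one turnover by hand, with reagent taken as charged and the back steps ignored. Taking up reagent, releasing the group and letting go of the product cost 0.234 s together. Capture of starting material by catalyst intermediate A cost more as the starting material thinned. Summed over the charge, that cost made the fraction left fall exponentially, a pseudo-first-order decay with rate constant 0.0560 s⁻¹, during whatever time the fixed costs left over. This spare time, the run time less the fixed cost of turning over the whole charge, was 43.2 s. It left a fraction 8.91% unreacted. The scavenger does not enter the spare time, so I reckoned 91.1% for summer, 91.1% for noon and 91.1% for spring.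

In summer the scavenger charge was smaller than the starting material charge, and by my reckoning it fell short of the released group at the end by 11.1% of the starting material. I reckoned that much free released group to push catalyst intermediate C back at 4.42% of the rate at which it went forward. Even counted as that share of the whole conversion, this late loss stayed below the mark of 5 percentage points. So I expected no change.

The forecast gave 89%, 90% and 90%, with no change, holding that “raising the scavenger changes conversion by only about a point”. The simulation gave 90.9%, 90.9% and 91.0%, with no change: the scavenger moved the result by 0.076 points.

Noon had not come to rest at 1.5 min: it still held 9.09% of its starting material. Ten times the time raised the spare time to 853 s, which is 47.8 exponential lifetimes, and summer, noon and spring reached 100%, 100% and 100%. In the neighbour of noon with 5.0 × 10⁻⁴ M of starting material, the spare time of 78.3 s left 1.25% by hand, and that flask held 1.3%. In noon itself, at 15.0 min, free reagent had fallen from 17.1% to 8.64%, and catalyst intermediate A, the resting state, held 100% of the catalyst.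

The numbers of this flask were drawn at random within sensible limits; the rest is arithmetic.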